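The constants were set for the occasion; the flask was simulated.

I began from the constants: 573 M⁻² s⁻¹, 1550 M⁻² s⁻¹ and 0.0236 M⁻¹ s⁻¹ each multiply the same product, c(partner) times c(free catalyst).

    solid reagent ⇌ partner, rate k1*(cs1 - [partner]) while solid is left; crystals form when [partner] > cs1 (cs1 = 37 mM, k1 = 0.0256 s⁻¹)
    partner + free catalyst + right-handed substrate → free catalyst + right-handed product (k2 = 573 M⁻² s⁻¹)
    partner + free catalyst → spent catalyst (k3 = 0.0236 M⁻¹ s⁻¹)
    partner + free catalyst + left-handed substrate → free catalyst + left-handed product (k4 = 1550 M⁻² s⁻¹)

left-handed substrate 0.10 M; solid reagent 0.300 M; free catalyst 0.10 mM; right-handed substrate 0.10 M; time 2.5 h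

- how much of the left-handed substrate and right-handed substrate together has reacted by 2.5 h
- how much left-handed product there is at 2.5 h, in percent of the left-handed substrate and right-handed substrate together charged
- how much right-handed product there is at 2.5 h, in percent of the left-handed substrate and right-handed substrate together charged
- how much right-handed substrate there is at 2.5 h, in percent of the left-handed substrate and right-handed substrate together charged

- free catalyst is single-handed; left-handed substrate and right-handed substrate are mirror images of each other, charged as a racemate, each of them at the stated concentration
- solid reagent is a solid; its amount is given per volume of the solution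
- at the start none of the solid reagent is in solution
- run time (flask): 2.5 h

The solid reagent feeds the partner towards 37 mM on a time of about 39.1 s, far shorter than the run, so I froze c(partner) there. Free catalyst then lasts 0.318 h, shorter than the run of 2.5 h, so I expected 0.0385% of it to remain at the end.

But the frozen value was needed for that check and no further. Each of the steps with those constants counts the time integral of c(partner) times c(free catalyst), which I called the exposure. Free and spent catalyst together stay at 0.10 mM, so dividing that charge by 0.0236 M⁻¹ s⁻¹ gives the exposure budget, 0.00424 M^2 s.

Each substrate falls by e to the power of minus its constant times the exposure. The right-handed substrate therefore keeps 8.81% of its charge and the left-handed substrate 0.140%, a selectivity factor of 2.71. This spending takes 0.191 M of partner, less than the 0.300 M charged. I committed to a conversion of 95.5% and y_S of 4.41%.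

The forecast gave 95.5%, 49.93%, 45.58% and 4.42%, reasoning that “The catalyst is therefore essentially dead”.

The flask gave 95.5%, 49.9%, 45.6% and 4.42%, with free catalyst at 0.0477% at 2.50 h. At 0.250 h, spent catalyst stood at 45.4%; that share of the budget gives right-handed substrate of 16.6%, and the flask held 16.6%.

The neighbour flask with 0.12 M of solid reagent holds less than the 0.191 M the budget asks, so I reckoned its conversion as that charge over both substrates, 60.0%. It gave 60.0%, with solid reagent at 0% and free catalyst at 77.3%.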